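All runs come from a simulation from invented constants; noise was put on by code.

1.10 equivalents of partner stand in this flask, fewer than the 2 a substrate takes to reach double product, so partner is the limiting reagent, and a first estimate pairs it off into 55.0 % double product.

| setting | blue | flask |
|---|---|---|
| substrate | 0.050 M | 0.050 M |
| partner | 0.028 M | 0.0550 M |
| remark | run made earlier |  |
| time |  | 3.0 d |

blue run (percent of the substrate charged)

| time / h | double product / % | substrate / % |
|---|---|---|
| 1.33 | 9.9 | 55.9 |
| 4.00 | 8.2 | 55.8 |
| 8.00 | 5.7 | 55.5 |
| 12.0 | 3.1 | 55.3 |
| 15.0 | 2.3 | 55.8 |
| 20.0 | 0.8 | 55.6 |

(scatter of a reading: 0.3 percentage points)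

1. the best time, 3.0 d at the latest, for double product
2. the amount of double product, in percent of the substrate charged, at that time

- the numbers in the tables scatter with a standard deviation of 0.3 percentage points
- a reading or a percentage of double product counts all its forms, free or not

The blue run objects. Its substrate stands level at a mean of 55.6 %, and with 0.560 equivalents the partner balance leaves 11.6 % double product and 32.7 % first product, far more first product, so pairing fails. Two steps with equal constants would give first product −s·ln s = 32.6 % for substrate fraction s, which agrees. For e equivalents, c(partner)/c(substrate), with τ the rate constant times c(partner) summed over the run and d the fraction of substrate in double product, this reads: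

τ = ln[(2 + τ)/(2 − e)], s = exp(−τ), d = 1 − s − τ·s

In this flask τ = 1.30, s = 27.3 %, and d = 37.3 %, the loss-free yield, the double product that the two steps make if none of it is lost.

But double product falls with time in the blue run. The blue reading at 1.33 h lies 1.7 percentage points under its balance, while the later straight fall, carried back, explains 0.85 points, less. That fall is nearly straight rather than proportional to the amount, and the blue run and this flask hold the same substrate charge, so this reckoning takes the gap, itself a reading with its scatter, as the correction in points, which gives an estimate of about 35.5 % near 1.33 h for this flask.

The forecast gives 36 % at 1.2 h, “Allowing for slight loss”, slightly higher than this reckoning.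

The flask gives 35.4 % at 1.18 h.

    substrate + partner → first product (k = 2.40 M⁻¹ min⁻¹)
    partner + first product → double product (k = 2.30 M⁻¹ min⁻¹)
    crystals ⇌ double product, rate k3*(cs3 - [double product]) while solid is left; crystals form when [double product] > cs3 (solubility = 2.70 mM, k = 0.210 min⁻¹)
    double product → over-reaction product (k = 0.00240 min⁻¹)

This peak stands 1.9 points under the loss-free yield, and at 3.00 d double product plus over-reaction product comes to 36.9 % in this flask. The neighbour charged with 0.093 M of partner has 1.86 equivalents, so τ = 3.71 and its loss-free yield is 88.5 %. Its peak reaches 84.0 %, and at 3.00 d it holds 32.0 % double product, crystals counted, and 56.3 % over-reaction product, together 88.3 %.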